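**Retrosynthetic overview**
1. Target as read: (S)-2-aryl-6-methylhepta-1,5-dien-3-yl angelate, with aryl = 2-acetoxy-3,5-dihydroxy-4-methylphenyl and the ester (Z). End game from phenol-alcohol 15: phenol acetylation, angeloylation, desilylation.
2. Aryl–C2 bond: Negishi coupling of the arylzinc made by carbamate-directed ortho-metalation of 5 with the chiral 2-chloroallyl carbamate 11.
3. Key C2–C3 bond, made with reversed polarity: the carbinol carbon C3 acts as a nucleophile (sparteine-lithiated, zinc-transmetalated carbamate of homoprenol, an α-oxy carbanion) and is joined to the electrophilic carbon of 1,1-dichloroethene. This step sets the (S) centre.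
4. Arene 5 from 2,4-dihydroxy-3-methylbenzaldehyde: silylation, Dakin-type oxidation (CHO becomes the oxygen that later carries the acetate), carbamoylation.
5. No ring is formed; the benzene ring is bought intact.

**Route**

Step 1
Reactants: 1 2,4-dihydroxy-3-methylbenzaldehyde
Product: 2 3-methyl-2,4-bis(triisopropylsilyloxy)benzaldehyde
Conditions: TIPSOTf (2.4 equiv), 2,6-lutidine (3 equiv), CH2Cl2, 0 °C → rt
Reagents that add atoms: triisopropylsilyl trifluoromethanesulfonate, CC(C)[Si](OS(=O)(=O)C(F)(F)F)(C(C)C)C(C)C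
Why: Phenol silylation with the silyl triflate, which also reaches the hindered hydrogen-bonded 2-OH; TIPS is chosen because it resists alkyllithiums, LiAlH4 and O→O silyl migration yet is removed by fluoride at the end.

Step 2
Reactants: 2 3-methyl-2,4-bis(triisopropylsilyloxy)benzaldehyde
Product: 4 3-methyl-2,4-bis(triisopropylsilyloxy)phenol, via aryl formate 3 (not isolated)
Conditions: mCPBA (1.5 equiv), CH2Cl2, 0 °C → rt; aq Na2S2O3/NaHCO3 wash; then Et3N (cat.), MeOH, 0 °C
Reagents that add atoms: 3-chloroperbenzoic acid, OOC(=O)c1cccc(Cl)c1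
Why: Dakin-type Baeyer–Villiger oxidation, in which the electron-rich o,p-disilyloxyaryl group migrates to give the aryl formate, which is then methanolysed to the phenol.

Step 3
Reactants: 4 3-methyl-2,4-bis(triisopropylsilyloxy)phenol
Product: 5 3-methyl-2,4-bis(triisopropylsilyloxy)phenyl N,N-diethylcarbamate
Conditions: Et2NCOCl (1.5 equiv), NaH (1.2 equiv, added last), THF, 0 °C → rt
Reagents that add atoms: N,N-diethylcarbamoyl chloride, CCN(CC)C(=O)Cl
Why: O-Carbamoylation of the phenoxide, trapped as it forms so that the neighbouring TIPS group has no time to migrate; it places the strongest oxygen-based directing group for ortho-metalation on the oxygen that is later acetylated.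

Step 4
Reactants: 6 4-methylpent-3-en-1-ol
Product: 7 4-methylpent-3-en-1-yl N,N-diisopropylcarbamate
Conditions: i-Pr2NCOCl (1.2 equiv), Et3N (1.5 equiv), CH2Cl2, reflux
Reagents that add atoms: N,N-diisopropylcarbamoyl chloride, CC(C)N(C(C)C)C(=O)Cl
Why: Carbamoylation of a primary alcohol; the hindered carbamate is the directing and stabilising group needed for Hoppe α-lithiation.

Step 5
Reactants: 7 4-methylpent-3-en-1-yl N,N-diisopropylcarbamate; 8 1,1-dichloroethene
Product: 11 (S)-2-chloro-6-methylhepta-1,5-dien-3-yl N,N-diisopropylcarbamate, via lithio carbamate 9 (not isolated), via alkylzinc chloride 10 (not isolated)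
Conditions: s-BuLi (1.3 equiv), (+)-sparteine (1.3 equiv), Et2O, −78 °C, 5 h; ZnCl2 (1.4 equiv, in THF), −78 °C → rt; then Pd(OAc)2 (5 mol %), t-Bu3P·HBF4 (10 mol %), 8 (10 equiv), rt → 35 °C, sealed vessel
Reagents that add atoms: none
Why: Proposed new method: s-BuLi/(+)-sparteine removes the pro-R α-proton of 7 (Hoppe asymmetric deprotonation) to give a configurationally stable α-oxy carbanion, which is carried with retention through Li→Zn→Pd transmetalation and reductive elimination onto the electrophilic carbon of 8 (oxidative addition into one activated geminal C–Cl bond, with excess 8 keeping it to mono-coupling), so the (S) centre is set directly, and chelation of the carbamate C=O to Pd should hold back β-hydride elimination; the closest known reactions are the stereoretentive sparteine-lithiation/zinc/Negishi α-arylation of O-alkyl carbamates and N-Boc amines and the selective Pd mono-coupling of organozincs with 1,1-dichloroethene.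

Step 6
Reactants: 5 3-methyl-2,4-bis(triisopropylsilyloxy)phenyl N,N-diethylcarbamate; 11 (S)-2-chloro-6-methylhepta-1,5-dien-3-yl N,N-diisopropylcarbamate
Product: 14 (S)-2-[2-(N,N-diethylcarbamoyloxy)-4-methyl-3,5-bis(triisopropylsilyloxy)phenyl]-6-methylhepta-1,5-dien-3-yl N,N-diisopropylcarbamate, via aryllithium 12 (not isolated), via arylzinc chloride 13 (not isolated)
Conditions: 5 (1.5 equiv), s-BuLi (1.5 equiv), TMEDA (1.6 equiv), THF, −78 °C, 1 h; ZnCl2 (1.7 equiv), −78 °C → rt; then 11 (1.0 equiv), Pd2(dba)3 (2.5 mol %), SPhos (10 mol %), THF, 60 °C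
Reagents that add atoms: none
Why: Carbamate-directed ortho-lithiation (Snieckus) occurs only at the free position next to the carbamate because the silyl ethers do not direct, and the derived arylzinc undergoes Negishi coupling with the alkenyl chloride under a bulky biarylphosphine catalyst without touching the stereocentre.

Step 7
Reactants: 14 (S)-2-[2-(N,N-diethylcarbamoyloxy)-4-methyl-3,5-bis(triisopropylsilyloxy)phenyl]-6-methylhepta-1,5-dien-3-yl N,N-diisopropylcarbamate
Product: 15 (S)-2-[2-hydroxy-4-methyl-3,5-bis(triisopropylsilyloxy)phenyl]-6-methylhepta-1,5-dien-3-ol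
Conditions: LiAlH4 (6 equiv), THF, 0 → 50 °C; Rochelle-salt work-up (no acid)
Reagents that add atoms: none
Why: Hydride reduction cleaves both the aryl and the hindered alkyl carbamate (each ends as an N-methylamine) with retention at C3, and the neutral work-up avoids acid-promoted cyclisation of the o-hydroxyaryl allylic alcohol.

Step 8
Reactants: 15 (S)-2-[2-hydroxy-4-methyl-3,5-bis(triisopropylsilyloxy)phenyl]-6-methylhepta-1,5-dien-3-ol
Product: 16 (S)-2-[2-acetoxy-4-methyl-3,5-bis(triisopropylsilyloxy)phenyl]-6-methylhepta-1,5-dien-3-ol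
Conditions: Ac2O (1.2 equiv), K2CO3 (1.5 equiv), acetone, 0 °C
Reagents that add atoms: acetic anhydride, CC(=O)OC(C)=O
Why: Chemoselective O-acetylation, since carbonate ionises only the phenol and the phenoxide is acylated far faster than the neutral hindered secondary alcohol.

Step 9
Reactants: 16 (S)-2-[2-acetoxy-4-methyl-3,5-bis(triisopropylsilyloxy)phenyl]-6-methylhepta-1,5-dien-3-ol; 17 angelic acid, (Z)-2-methylbut-2-enoic acid
Product: 18 (S)-2-[2-acetoxy-4-methyl-3,5-bis(triisopropylsilyloxy)phenyl]-6-methylhepta-1,5-dien-3-yl (Z)-2-methylbut-2-enoate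
Conditions: 17 (3 equiv), 2,4,6-Cl3C6H2COCl (3 equiv), Et3N (3 equiv), toluene, rt, 2 h; then 16, 80 °C, no DMAP
Reagents that add atoms: none
Why: Yamaguchi-type esterification through the angelic 2,4,6-trichlorobenzoic mixed anhydride, run without DMAP to avoid Z→E isomerisation to the tiglate; the C3–O bond is not broken, so the configuration is kept.

Step 10
Reactants: 18 (S)-2-[2-acetoxy-4-methyl-3,5-bis(triisopropylsilyloxy)phenyl]-6-methylhepta-1,5-dien-3-yl (Z)-2-methylbut-2-enoate
Product: 19 (S)-2-(2-acetoxy-3,5-dihydroxy-4-methylphenyl)-6-methylhepta-1,5-dien-3-yl (Z)-2-methylbut-2-enoate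
Conditions: TBAF (2.5 equiv), AcOH (3 equiv), THF, 0 °C
Reagents that add atoms: none
Why: Fluoride desilylation of the two aryl silyl ethers, buffered with acetic acid so the phenoxides are protonated at once and neither ester is cleaved nor the acetyl group moved to the neighbouring 3-OH.

**Compound list**
1 | 2,4-dihydroxy-3-methylbenzaldehyde | O=Cc1ccc(O)c(C)c1O | starting material
2 | 3-methyl-2,4-bis(triisopropylsilyloxy)benzaldehyde | O=Cc1ccc(O[Si](C(C)C)(C(C)C)C(C)C)c(C)c1O[Si](C(C)C)(C(C)C)C(C)C | intermediate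
3 | 3-methyl-2,4-bis(triisopropylsilyloxy)phenyl formate (not isolated) | O=COc1ccc(O[Si](C(C)C)(C(C)C)C(C)C)c(C)c1O[Si](C(C)C)(C(C)C)C(C)C | intermediate
4 | 3-methyl-2,4-bis(triisopropylsilyloxy)phenol | Oc1ccc(O[Si](C(C)C)(C(C)C)C(C)C)c(C)c1O[Si](C(C)C)(C(C)C)C(C)C | intermediate
5 | 3-methyl-2,4-bis(triisopropylsilyloxy)phenyl N,N-diethylcarbamate | CCN(CC)C(=O)Oc1ccc(O[Si](C(C)C)(C(C)C)C(C)C)c(C)c1O[Si](C(C)C)(C(C)C)C(C)C | intermediate
6 | 4-methylpent-3-en-1-ol | CC(C)=CCCO | starting material
7 | 4-methylpent-3-en-1-yl N,N-diisopropylcarbamate | CC(C)=CCCOC(=O)N(C(C)C)C(C)C | intermediate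
8 | 1,1-dichloroethene | C=C(Cl)Cl | starting material
9 | (R)-1-lithio-4-methylpent-3-en-1-yl N,N-diisopropylcarbamate, (+)-sparteine complex (not isolated) | [Li][C@H](CC=C(C)C)OC(=O)N(C(C)C)C(C)C | intermediate
10 | (R)-1-(chlorozincio)-4-methylpent-3-en-1-yl N,N-diisopropylcarbamate (not isolated) | Cl[Zn][C@H](CC=C(C)C)OC(=O)N(C(C)C)C(C)C | intermediate
11 | (S)-2-chloro-6-methylhepta-1,5-dien-3-yl N,N-diisopropylcarbamate | C=C(Cl)[C@H](CC=C(C)C)OC(=O)N(C(C)C)C(C)C | intermediate
12 | 6-lithio-3-methyl-2,4-bis(triisopropylsilyloxy)phenyl N,N-diethylcarbamate (not isolated) | [Li]c1cc(O[Si](C(C)C)(C(C)C)C(C)C)c(C)c(O[Si](C(C)C)(C(C)C)C(C)C)c1OC(=O)N(CC)CC | intermediate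
13 | 6-(chlorozincio)-3-methyl-2,4-bis(triisopropylsilyloxy)phenyl N,N-diethylcarbamate (not isolated) | Cl[Zn]c1cc(O[Si](C(C)C)(C(C)C)C(C)C)c(C)c(O[Si](C(C)C)(C(C)C)C(C)C)c1OC(=O)N(CC)CC | intermediate
14 | (S)-2-[2-(N,N-diethylcarbamoyloxy)-4-methyl-3,5-bis(triisopropylsilyloxy)phenyl]-6-methylhepta-1,5-dien-3-yl N,N-diisopropylcarbamate | C=C(c1cc(O[Si](C(C)C)(C(C)C)C(C)C)c(C)c(O[Si](C(C)C)(C(C)C)C(C)C)c1OC(=O)N(CC)CC)[C@H](CC=C(C)C)OC(=O)N(C(C)C)C(C)C | intermediate
15 | (S)-2-[2-hydroxy-4-methyl-3,5-bis(triisopropylsilyloxy)phenyl]-6-methylhepta-1,5-dien-3-ol | C=C(c1cc(O[Si](C(C)C)(C(C)C)C(C)C)c(C)c(O[Si](C(C)C)(C(C)C)C(C)C)c1O)[C@H](CC=C(C)C)O | intermediate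
16 | (S)-2-[2-acetoxy-4-methyl-3,5-bis(triisopropylsilyloxy)phenyl]-6-methylhepta-1,5-dien-3-ol | C=C(c1cc(O[Si](C(C)C)(C(C)C)C(C)C)c(C)c(O[Si](C(C)C)(C(C)C)C(C)C)c1OC(C)=O)[C@H](CC=C(C)C)O | intermediate
17 | angelic acid, (Z)-2-methylbut-2-enoic acid | OC(=O)/C(C)=C\C | starting material
18 | (S)-2-[2-acetoxy-4-methyl-3,5-bis(triisopropylsilyloxy)phenyl]-6-methylhepta-1,5-dien-3-yl (Z)-2-methylbut-2-enoate | C=C(c1cc(O[Si](C(C)C)(C(C)C)C(C)C)c(C)c(O[Si](C(C)C)(C(C)C)C(C)C)c1OC(C)=O)[C@H](CC=C(C)C)OC(=O)/C(C)=C\C | intermediate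
19 | (S)-2-(2-acetoxy-3,5-dihydroxy-4-methylphenyl)-6-methylhepta-1,5-dien-3-yl (Z)-2-methylbut-2-enoate | C=C(c1cc(O)c(C)c(O)c1OC(C)=O)[C@H](CC=C(C)C)OC(=O)/C(C)=C\C | target

**Step count**
Total: 10 steps. Longest linear sequence: 8 steps (1, 2, 3, 6, 7, 8, 9, 10); the side branch is steps 4 and 5.

**Three steps most likely to fail**

Step 5. The α-oxyalkyl palladium intermediate has allylic β-hydrogens, so β-hydride elimination to a dienyl carbamate, slow transmetalation or loss of er could defeat the coupling. The fallback avoids a Pd step at this carbon. It sets out from 7: the lithio carbamate 9 is made as before and acylated directly with N-methoxy-N-methylacetamide (−78 °C, retention) to give (S)-6-methyl-2-oxohept-5-en-3-yl N,N-diisopropylcarbamate F1. Kinetic enolisation on the methyl side (KHMDS, PhNTf2, THF, −78 °C) gives the enol triflate (S)-6-methyl-2-(trifluoromethylsulfonyloxy)hepta-1,5-dien-3-yl N,N-diisopropylcarbamate F2. F2 takes the place of 11 in the coupling with arylzinc 13 under the step 6 conditions, and the route is rejoined at 14.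

Step 6. Oxidative addition into the hindered 2-chloroallyl carbamate may be slow, and the vinyl-palladium species could lose the β-carbamate to give an allene. The fallback inverts the roles of the partners. It sets out from 5: aryllithium 12 is quenched with N-methoxy-N-methylacetamide to give 6-acetyl-3-methyl-2,4-bis(triisopropylsilyloxy)phenyl N,N-diethylcarbamate F3. KHMDS and PhNTf2 (THF, −78 °C) convert it to 3-methyl-2,4-bis(triisopropylsilyloxy)-6-[1-(trifluoromethylsulfonyloxy)vinyl]phenyl N,N-diethylcarbamate F4. This far more reactive alkenyl triflate is coupled with the chiral alkylzinc 10 (made from 7 as in step 5) under Pd(OAc)2/t-Bu3P, which gives 14 directly.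

Step 9. The alcohol is hindered, angelate can isomerise to tiglate, and at 80 °C the aryl acetate could transfer to the neighbouring secondary oxygen. The fallback builds the angelate double bond on the ester at low temperature. It sets out from 16, which is esterified at rt with 2-[bis(2,2,2-trifluoroethoxy)phosphoryl]propanoic acid (EDC·HCl, cat. DMAP, CH2Cl2) to give (S)-2-[2-acetoxy-4-methyl-3,5-bis(triisopropylsilyloxy)phenyl]-6-methylhepta-1,5-dien-3-yl 2-[bis(2,2,2-trifluoroethoxy)phosphoryl]propanoate F5. A Z-selective Still–Gennari olefination with acetaldehyde (KHMDS, 18-crown-6, THF, −78 °C) then gives the angelate, and the route is rejoined at 18.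

**Further compounds**
F1 | step 5 | (S)-6-methyl-2-oxohept-5-en-3-yl N,N-diisopropylcarbamate | CC(=O)[C@H](CC=C(C)C)OC(=O)N(C(C)C)C(C)C
F2 | step 5 | (S)-6-methyl-2-(trifluoromethylsulfonyloxy)hepta-1,5-dien-3-yl N,N-diisopropylcarbamate | C=C(OS(=O)(=O)C(F)(F)F)[C@H](CC=C(C)C)OC(=O)N(C(C)C)C(C)C
F3 | step 6 | 6-acetyl-3-methyl-2,4-bis(triisopropylsilyloxy)phenyl N,N-diethylcarbamate | CC(=O)c1cc(O[Si](C(C)C)(C(C)C)C(C)C)c(C)c(O[Si](C(C)C)(C(C)C)C(C)C)c1OC(=O)N(CC)CC
F4 | step 6 | 3-methyl-2,4-bis(triisopropylsilyloxy)-6-[1-(trifluoromethylsulfonyloxy)vinyl]phenyl N,N-diethylcarbamate | C=C(OS(=O)(=O)C(F)(F)F)c1cc(O[Si](C(C)C)(C(C)C)C(C)C)c(C)c(O[Si](C(C)C)(C(C)C)C(C)C)c1OC(=O)N(CC)CC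
F5 | step 9 | (S)-2-[2-acetoxy-4-methyl-3,5-bis(triisopropylsilyloxy)phenyl]-6-methylhepta-1,5-dien-3-yl 2-[bis(2,2,2-trifluoroethoxy)phosphoryl]propanoate (both epimers at the phosphonate carbon) | C=C(c1cc(O[Si](C(C)C)(C(C)C)C(C)C)c(C)c(O[Si](C(C)C)(C(C)C)C(C)C)c1OC(C)=O)[C@H](CC=C(C)C)OC(=O)C(C)P(=O)(OCC(F)(F)F)OCC(F)(F)F
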